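Locants: oxane O1, C2 (chain), C3, C4 (OH), C5, C6 (ring B); chain C1' (on C2) and C2' (on ring A). Enabling feature: C2 reaches ring A through exactly two carbons. O1–C2–C1' therefore maps onto the O–CH=CH2 of a vinyl ether, C2' plus ring A onto an aromatic aldehyde, and C3–C4–C5 onto a 2-(silylmethyl)allyl unit.
Cuts: C4–OH goes back to C4=O and then to C4=CH2, and a hydroxyl is restored at C2'. C1'–C2' and C2–C3 are then cut together, followed by O1–C2 (vinyl transfer) and last C5–C6 (allylation of the ring B aldehyde).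
Forward: the ring B aldehyde and a bifunctional allyl stannane/silane give the C6 carbinol, and O1 is vinylated. One Lewis acid cascade with the ring A aldehyde then joins the chain and closes the oxane, the only ring that has to be made.
Stereochemistry: C6 (S) comes from the (S)-BINOL–Ti(OiPr)4 catalyst. C2 follows from C6 through a chair closure with both groups equatorial. C4 (R) comes from axial hydride attack on the 2,6-cis oxan-4-one, and the uncontrolled C2' carbinol is deleted.
Electronic control: pivalates keep ring B electron-poor and a benzyl ether keeps ring A electron-rich. Only the C2'–O bond ionises in the later deoxygenation, and the benzylic C6–O1 bond stays closed throughout.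

Key step: step 5

Assumption: the (S)-BINOL–Ti(OiPr)4 catalyst is taken to attack the Si face of the ring B aldehyde, as it does with other aromatic aldehydes; if the sense were opposite, (R)-BINOL would be used.

Step 1
Reactants: 1 3,4-dihydroxy-5-methoxybenzaldehyde (5-hydroxyvanillin)
Product: 2 3-methoxy-4,5-bis(pivaloyloxy)benzaldehyde
Conditions: PivCl (2.5 equiv), Et3N (3 equiv), DMAP (10 mol %), CH2Cl2, 0 °C to rt
Reagents that add atoms: pivaloyl chloride, CC(C)(C)C(=O)Cl
Why: DMAP-catalysed O-acylation of both phenols, giving bulky electron-withdrawing esters that lower the electron density of ring B and should last until the final methanolysis.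

Step 2
Reactants: 3 2-(chloromethyl)allyltrimethylsilane
Product: 4 tributyl[2-(trimethylsilylmethyl)allyl]stannane
Conditions: Bu3SnH, LiN(iPr)2, THF, 0 °C; then 3, −78 °C to rt
Reagents that add atoms: tributyltin hydride, CCCC[SnH](CCCC)CCCC
Why: Nucleophilic displacement of the primary allylic chloride by Bu3SnLi, in which direct (SN2) and transposed (SN2') attack lead to the same stannane.

Step 3
Reactants: 2 3-methoxy-4,5-bis(pivaloyloxy)benzaldehyde; 4 tributyl[2-(trimethylsilylmethyl)allyl]stannane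
Product: 6 (S)-1-[3-methoxy-4,5-bis(pivaloyloxy)phenyl]-3-(trimethylsilylmethyl)but-3-en-1-ol, via tributylstannyl ether 5 (not isolated)
Conditions: (S)-BINOL (20 mol %), Ti(OiPr)4 (10 mol %), 4 Å MS, CH2Cl2, reflux then −20 °C; sat. aq NaHCO3
Reagents that add atoms: none
Why: Keck asymmetric allylation, in which the BINOL–titanium Lewis acid activates 2 and the allylstannane end (far more nucleophilic than the allylsilane end) adds in SE2' fashion to the Si face, setting C6 as (S) and leaving the allylsilane in place.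

Step 4
Reactants: 6 (S)-1-[3-methoxy-4,5-bis(pivaloyloxy)phenyl]-3-(trimethylsilylmethyl)but-3-en-1-ol; 7 butyl vinyl ether
Product: 8 (S)-1-[3-methoxy-4,5-bis(pivaloyloxy)phenyl]-1-(vinyloxy)-3-(trimethylsilylmethyl)but-3-ene
Conditions: Pd(OCOCF3)2 (5 mol %), 4,7-diphenyl-1,10-phenanthroline (5 mol %), Et3N (10 mol %), 7 as solvent, 75 °C
Reagents that add atoms: none
Why: Transfer vinylation (vinyl ether exchange) by oxypalladation–deoxypalladation at a divalent palladium–phenanthroline centre, driven by the large excess of 7 and run in a basic medium that touches neither C6 nor the pivalates.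

Step 5
Reactants: 8 (S)-1-[3-methoxy-4,5-bis(pivaloyloxy)phenyl]-1-(vinyloxy)-3-(trimethylsilylmethyl)but-3-ene; 9 4-benzyloxy-3-methoxybenzaldehyde
Product: 12 1-(4-benzyloxy-3-methoxyphenyl)-2-{(2R,6S)-6-[3-methoxy-4,5-bis(pivaloyloxy)phenyl]-4-methylideneoxan-2-yl}ethanol (both C2' epimers), via oxocarbenium ion 10 (not isolated), via difluoroboryl ether 11 (not isolated)
Conditions: 9 (1.5 equiv), BF3·OEt2 (2.5 equiv), 2,6-di-tert-butyl-4-methylpyridine (2 equiv), CH2Cl2, −78 °C; sat. aq NaHCO3 at −78 °C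
Reagents that add atoms: none
Why: BF3 activates aldehyde 9, the unsubstituted CH2 terminus of the vinyl ether in 8 adds to it (C1'–C2' bond), and because an alkyl enol ether has no group to shed the charge stays at C2 as oxocarbenium ion 10. The =CH2 end of the tethered allylsilane then attacks C2 (C2–C3 bond), the silyl group leaves as Me3SiF from the β-silyl-stabilised C4 position to unveil the exocyclic alkene, and boryl ether 11 is hydrolysed to 12 by the cold bicarbonate quench. The closest known reaction type is the Mukaiyama aldol–Prins cascade of allylsilane-bearing homoallylic vinyl ethers with aldehydes, of which this is a direct application. The oxane closes in a 6-endo-trig mode (the C2=O1 and the C3=C4 π bonds both lie inside the forming ring) through a chair with an (E)-oxocarbenium ion. C2 is controlled by C6, since the ring B aryl group and the C1' chain both take equatorial places in that chair and so end up 2,6-cis (2R,6S in 12), whereas C2' forms without control and is deleted in step 8. Needed are attack on 9 by the vinyl ether ahead of the allylsilane, which the open oxygen-activated CH2 terminus provides as in the parent cascade, capture of 10 before it meets a second vinyl ether, which the intramolecular allylsilane provides, and a C6–O1 bond that neither ionises nor enters a 2-oxonia-Cope exchange, which the two pivalates on ring B, −78 °C and the hindered pyridine base provide.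

Step 6
Reactants: 12 1-(4-benzyloxy-3-methoxyphenyl)-2-{(2R,6S)-6-[3-methoxy-4,5-bis(pivaloyloxy)phenyl]-4-methylideneoxan-2-yl}ethanol (both C2' epimers)
Product: 14 (2S,6S)-2-[2-(4-benzyloxy-3-methoxyphenyl)-2-hydroxyethyl]-6-[3-methoxy-4,5-bis(pivaloyloxy)phenyl]oxan-4-one (both C2' epimers), via vicinal diol 13 (not isolated)
Conditions: OsO4 (3 mol %), NaIO4 (4 equiv), 2,6-lutidine (2 equiv), dioxane–H2O, rt
Reagents that add atoms: osmium tetroxide, O=[Os](=O)(=O)=O (delivers the oxygen, catalytic); sodium periodate, [Na+].[O-]I(=O)(=O)=O (terminal oxygen source)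
Why: Lemieux–Johnson oxidation, in which the exocyclic 1,1-disubstituted alkene is the only olefin present and is dihydroxylated and cleaved in one pot while 2,6-lutidine buffers the mixture so that the β-alkoxy ketone stays closed.

Step 7
Reactants: 14 (2S,6S)-2-[2-(4-benzyloxy-3-methoxyphenyl)-2-hydroxyethyl]-6-[3-methoxy-4,5-bis(pivaloyloxy)phenyl]oxan-4-one (both C2' epimers)
Product: 15 (2R,4R,6S)-2-[2-(4-benzyloxy-3-methoxyphenyl)-2-hydroxyethyl]-6-[3-methoxy-4,5-bis(pivaloyloxy)phenyl]oxan-4-ol (all-cis ring; both C2' epimers)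
Conditions: NaBH4, MeOH–THF, −20 °C
Reagents that add atoms: none
Why: Substrate-controlled borohydride reduction, in which the 2,6-cis oxan-4-one sits in a chair with both substituents equatorial and the small hydride attacks axially, giving the equatorial (4R) alcohol cis to both side groups.

Step 8
Reactants: 15 (2R,4R,6S)-2-[2-(4-benzyloxy-3-methoxyphenyl)-2-hydroxyethyl]-6-[3-methoxy-4,5-bis(pivaloyloxy)phenyl]oxan-4-ol (both C2' epimers)
Product: 17 (2S,4R,6S)-2-[2-(4-benzyloxy-3-methoxyphenyl)ethyl]-6-[3-methoxy-4,5-bis(pivaloyloxy)phenyl]oxan-4-ol, via benzylic cation 16 (not isolated)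
Conditions: Et3SiH (5 equiv), CF3CO2H (5 equiv), CH2Cl2, 0 °C; aq NaHCO3
Reagents that add atoms: none
Why: Ionic hydrogenation (Kursanov–Parnes type), in which only the C2' carbinol para to the benzyloxy group of electron-rich ring A ionises to cation 16 and is quenched by Et3SiH, whereas C6–O1 sits on the pivalate-deactivated ring B and the C4 alcohol cannot ionise, so both C2' epimers converge on one compound.

Step 9
Reactants: 17 (2S,4R,6S)-2-[2-(4-benzyloxy-3-methoxyphenyl)ethyl]-6-[3-methoxy-4,5-bis(pivaloyloxy)phenyl]oxan-4-ol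
Product: 18 (2S,4R,6S)-2-[2-(4-hydroxy-3-methoxyphenyl)ethyl]-6-[3-methoxy-4,5-bis(pivaloyloxy)phenyl]oxan-4-ol
Conditions: H2 (1 atm), 10% Pd/C, EtOAc, rt
Reagents that add atoms: none
Why: Catalytic hydrogenolysis of the aryl benzyl ether under neutral conditions at one atmosphere, under which the cyclic secondary C6–O1 ether on the electron-poor ring B should react far more slowly.

Step 10
Reactants: 18 (2S,4R,6S)-2-[2-(4-hydroxy-3-methoxyphenyl)ethyl]-6-[3-methoxy-4,5-bis(pivaloyloxy)phenyl]oxan-4-ol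
Product: 19 (2S,4R,6S)-2-[2-(4-hydroxy-3-methoxyphenyl)ethyl]-6-(3,4-dihydroxy-5-methoxyphenyl)oxan-4-ol (CNP0399218.1)
Conditions: NaOMe (4 equiv), degassed MeOH, Ar, 0 °C to rt; then AcOH
Reagents that add atoms: none
Why: Zemplén-type transesterification, in which methoxide cleaves the two aryl pivalates (good phenoxide leaving groups) to methyl pivalate while exclusion of oxygen and the acidic quench protect the catechol and no stereocentre is touched.

Compound list
1 | 3,4-dihydroxy-5-methoxybenzaldehyde (5-hydroxyvanillin) | COc1cc(C=O)cc(O)c1O | starting material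
2 | 3-methoxy-4,5-bis(pivaloyloxy)benzaldehyde | COc1cc(C=O)cc(OC(=O)C(C)(C)C)c1OC(=O)C(C)(C)C | intermediate
3 | 2-(chloromethyl)allyltrimethylsilane | C=C(CCl)C[Si](C)(C)C | starting material
4 | tributyl[2-(trimethylsilylmethyl)allyl]stannane | C=C(C[Si](C)(C)C)C[Sn](CCCC)(CCCC)CCCC | intermediate
5 | (S)-tributylstannyl ether of 6 (not isolated) | C=C(C[Si](C)(C)C)C[C@@H](c1cc(OC(=O)C(C)(C)C)c(OC(=O)C(C)(C)C)c(OC)c1)O[Sn](CCCC)(CCCC)CCCC | intermediate
6 | (S)-1-[3-methoxy-4,5-bis(pivaloyloxy)phenyl]-3-(trimethylsilylmethyl)but-3-en-1-ol | C=C(C[Si](C)(C)C)C[C@@H](c1cc(OC(=O)C(C)(C)C)c(OC(=O)C(C)(C)C)c(OC)c1)O | intermediate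
7 | butyl vinyl ether | C=COCCCC | starting material
8 | (S)-1-[3-methoxy-4,5-bis(pivaloyloxy)phenyl]-1-(vinyloxy)-3-(trimethylsilylmethyl)but-3-ene (vinyl ether of 6) | C=C(C[Si](C)(C)C)C[C@@H](c1cc(OC(=O)C(C)(C)C)c(OC(=O)C(C)(C)C)c(OC)c1)OC=C | intermediate
9 | 4-benzyloxy-3-methoxybenzaldehyde | COc1cc(C=O)ccc1OCc1ccccc1 | starting material
10 | C2 oxocarbenium ion carrying the BF3-bound C2' alkoxide, zwitterion, C6 (S) (not isolated) | COc1cc(C(O[B-](F)(F)F)CC=[O+][C@@H](CC(=C)C[Si](C)(C)C)c2cc(OC(=O)C(C)(C)C)c(OC(=O)C(C)(C)C)c(OC)c2)ccc1OCc1ccccc1 | intermediate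
11 | C2' difluoroboryl ether of 12 (not isolated) | COc1cc(C(OB(F)F)C[C@H]2CC(=C)C[C@@H](c3cc(OC(=O)C(C)(C)C)c(OC(=O)C(C)(C)C)c(OC)c3)O2)ccc1OCc1ccccc1 | intermediate
12 | 1-(4-benzyloxy-3-methoxyphenyl)-2-{(2R,6S)-6-[3-methoxy-4,5-bis(pivaloyloxy)phenyl]-4-methylideneoxan-2-yl}ethanol, 2,6-cis, both C2' epimers | COc1cc(C(O)C[C@H]2CC(=C)C[C@@H](c3cc(OC(=O)C(C)(C)C)c(OC(=O)C(C)(C)C)c(OC)c3)O2)ccc1OCc1ccccc1 | intermediate
13 | 2,6-cis 4-hydroxy-4-(hydroxymethyl)oxane derived from 12, C4 and C2' unassigned (not isolated) | COc1cc(C(O)C[C@H]2CC(O)(CO)C[C@@H](c3cc(OC(=O)C(C)(C)C)c(OC(=O)C(C)(C)C)c(OC)c3)O2)ccc1OCc1ccccc1 | intermediate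
14 | (2S,6S)-2-[2-(4-benzyloxy-3-methoxyphenyl)-2-hydroxyethyl]-6-[3-methoxy-4,5-bis(pivaloyloxy)phenyl]oxan-4-one, both C2' epimers | COc1cc(C(O)C[C@H]2CC(=O)C[C@@H](c3cc(OC(=O)C(C)(C)C)c(OC(=O)C(C)(C)C)c(OC)c3)O2)ccc1OCc1ccccc1 | intermediate
15 | (2R,4R,6S)-2-[2-(4-benzyloxy-3-methoxyphenyl)-2-hydroxyethyl]-6-[3-methoxy-4,5-bis(pivaloyloxy)phenyl]oxan-4-ol, all-cis ring, both C2' epimers | COc1cc(C(O)C[C@H]2C[C@@H](O)C[C@@H](c3cc(OC(=O)C(C)(C)C)c(OC(=O)C(C)(C)C)c(OC)c3)O2)ccc1OCc1ccccc1 | intermediate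
16 | C2' benzylic cation derived from 15 (not isolated) | COc1cc([CH+]C[C@H]2C[C@@H](O)C[C@@H](c3cc(OC(=O)C(C)(C)C)c(OC(=O)C(C)(C)C)c(OC)c3)O2)ccc1OCc1ccccc1 | intermediate
17 | (2S,4R,6S)-2-[2-(4-benzyloxy-3-methoxyphenyl)ethyl]-6-[3-methoxy-4,5-bis(pivaloyloxy)phenyl]oxan-4-ol | COc1cc(CC[C@H]2C[C@@H](O)C[C@@H](c3cc(OC(=O)C(C)(C)C)c(OC(=O)C(C)(C)C)c(OC)c3)O2)ccc1OCc1ccccc1 | intermediate
18 | (2S,4R,6S)-2-[2-(4-hydroxy-3-methoxyphenyl)ethyl]-6-[3-methoxy-4,5-bis(pivaloyloxy)phenyl]oxan-4-ol | COc1cc(CC[C@H]2C[C@@H](O)C[C@@H](c3cc(OC(=O)C(C)(C)C)c(OC(=O)C(C)(C)C)c(OC)c3)O2)ccc1O | intermediate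
19 | (2S,4R,6S)-2-[2-(4-hydroxy-3-methoxyphenyl)ethyl]-6-(3,4-dihydroxy-5-methoxyphenyl)oxan-4-ol (CNP0399218.1) | COc1cc(CC[C@H]2C[C@@H](O)C[C@@H](c3cc(O)c(O)c(OC)c3)O2)ccc1O | target

Total step count: 10.
Longest linear sequence: 9 steps (1, 2, 6, 8, 12, 14, 15, 17, 18, 19). The branch from 3 through 4 is equally long.

Steps most likely to fail

1) Step 5, the cascade.
- **What may go wrong:** The electron-rich aldehyde 9 may react slowly. Hosomi–Sakurai attack by the allylsilane, protodesilylation or oligomerisation of the vinyl ether could then compete. The C2' boryl ether on ring A may also ionise before the quench.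
- **Fallback:** It sets out from 6 (with 9 as the source of the partner) and comes back at 17. The chain is brought in already deoxygenated, and the oxane is closed by an intermolecular allylsilane pyran annulation (silyl-Prins).
- Wittig reaction of 9 with Ph3P=CHCHO should give (E)-3-(4-benzyloxy-3-methoxyphenyl)prop-2-enal F1.
- Organocatalytic transfer hydrogenation (Hantzsch ester, dibenzylammonium trifluoroacetate) should give 3-(4-benzyloxy-3-methoxyphenyl)propanal F2.
- Treating 6 and F2 with TMSOTf in Et2O at −78 °C should give (2S,6S)-2-[2-(4-benzyloxy-3-methoxyphenyl)ethyl]-6-[3-methoxy-4,5-bis(pivaloyloxy)phenyl]-4-methylideneoxane F3.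
- OsO4–NaIO4 cleavage then leads to (2S,6S)-2-[2-(4-benzyloxy-3-methoxyphenyl)ethyl]-6-[3-methoxy-4,5-bis(pivaloyloxy)phenyl]oxan-4-one F4, and NaBH4 reduction of F4 gives 17.

2) Step 4, the vinyl transfer.
- **What may go wrong:** Desilylative palladation of the allylsilane may drain the divalent palladium catalyst. Exchange at the hindered secondary benzylic alcohol may stall, and the vinyl ether may hydrolyse during purification.
- **Fallback:** It sets out from 2 and comes back at 8. The vinyl ether is made before the allylsilane exists.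
- Si-face 2-bromoallylation of 2 should give (S)-3-bromo-1-[3-methoxy-4,5-bis(pivaloyloxy)phenyl]but-3-en-1-ol F5. The reagents are 2-bromoallyltributylstannane and the B-bromodiazaborolidine from 1,2-diphenylethylenediamine bis(4-toluenesulfonamide), in the enantiomeric form that serves this face, in CH2Cl2 at −78 °C.
- The vinyl transfer with 7 is then run on this silicon-free alcohol and gives (S)-3-bromo-1-[3-methoxy-4,5-bis(pivaloyloxy)phenyl]-1-(vinyloxy)but-3-ene F6.
- Negishi coupling of the alkenyl bromide with Me3SiCH2ZnCl and Pd(PPh3)4 (zerovalent palladium) in THF installs the silylmethyl group and delivers 8.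

3) Step 8, the deoxygenation.
- **What may go wrong:** The cation may be diverted into Friedel–Crafts self-alkylation of ring A or into proton loss toward the styrene. Acid may also begin to open the C6–O1 bond.
- **Fallback:** It sets out from 15 and comes back at 19. Hydride capture of a free cation is replaced by heterogeneous hydrogenolysis of an activated ester.
- Ac2O, pyridine and DMAP convert 15 into (2R,4R,6S)-4-acetoxy-2-[2-acetoxy-2-(4-benzyloxy-3-methoxyphenyl)ethyl]-6-[3-methoxy-4,5-bis(pivaloyloxy)phenyl]oxane F7.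
- H2 over 10% Pd/C in EtOAc removes the benzyl ether and the benzylic C2' acetate under neutral conditions. This gives (2S,4R,6S)-4-acetoxy-2-[2-(4-hydroxy-3-methoxyphenyl)ethyl]-6-[3-methoxy-4,5-bis(pivaloyloxy)phenyl]oxane F8.
- The conditions of step 10 cleave the C4 acetate together with the pivalates and give 19.

Further compounds
F1 | step 5 | (E)-3-(4-benzyloxy-3-methoxyphenyl)prop-2-enal | COc1cc(/C=C/C=O)ccc1OCc1ccccc1
F2 | step 5 | 3-(4-benzyloxy-3-methoxyphenyl)propanal | COc1cc(CCC=O)ccc1OCc1ccccc1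
F3 | step 5 | (2S,6S)-2-[2-(4-benzyloxy-3-methoxyphenyl)ethyl]-6-[3-methoxy-4,5-bis(pivaloyloxy)phenyl]-4-methylideneoxane | COc1cc(CC[C@H]2CC(=C)C[C@@H](c3cc(OC(=O)C(C)(C)C)c(OC(=O)C(C)(C)C)c(OC)c3)O2)ccc1OCc1ccccc1
F4 | step 5 | (2S,6S)-2-[2-(4-benzyloxy-3-methoxyphenyl)ethyl]-6-[3-methoxy-4,5-bis(pivaloyloxy)phenyl]oxan-4-one | COc1cc(CC[C@H]2CC(=O)C[C@@H](c3cc(OC(=O)C(C)(C)C)c(OC(=O)C(C)(C)C)c(OC)c3)O2)ccc1OCc1ccccc1
F5 | step 4 | (S)-3-bromo-1-[3-methoxy-4,5-bis(pivaloyloxy)phenyl]but-3-en-1-ol | C=C(Br)C[C@@H](c1cc(OC(=O)C(C)(C)C)c(OC(=O)C(C)(C)C)c(OC)c1)O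
F6 | step 4 | (S)-3-bromo-1-[3-methoxy-4,5-bis(pivaloyloxy)phenyl]-1-(vinyloxy)but-3-ene | C=C(Br)C[C@@H](c1cc(OC(=O)C(C)(C)C)c(OC(=O)C(C)(C)C)c(OC)c1)OC=C
F7 | step 8 | (2R,4R,6S)-4-acetoxy-2-[2-acetoxy-2-(4-benzyloxy-3-methoxyphenyl)ethyl]-6-[3-methoxy-4,5-bis(pivaloyloxy)phenyl]oxane, both C2' epimers | COc1cc(C(OC(C)=O)C[C@H]2C[C@@H](OC(C)=O)C[C@@H](c3cc(OC(=O)C(C)(C)C)c(OC(=O)C(C)(C)C)c(OC)c3)O2)ccc1OCc1ccccc1
F8 | step 8 | (2S,4R,6S)-4-acetoxy-2-[2-(4-hydroxy-3-methoxyphenyl)ethyl]-6-[3-methoxy-4,5-bis(pivaloyloxy)phenyl]oxane | COc1cc(CC[C@H]2C[C@@H](OC(C)=O)C[C@@H](c3cc(OC(=O)C(C)(C)C)c(OC(=O)C(C)(C)C)c(OC)c3)O2)ccc1O
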